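The constants I can get from these runs reduce to one clock: the fraction of substrate lost per minute, with time counted in turnovers of it.

| setting | violet | ochre | flask |
|---|---|---|---|
| substrate | 19 mM | 13 mM | 19 mM |
| gas phase | 1.1 mM (held) | 1.1 mM (held) | 1.1 mM (held) |
| catalyst | 0.19 mM | 0.19 mM | 0.19 mM |
| remark | the very flask that is asked about, followed so far | run made earlier |  |
| time |  |  | 80 min |

- violet (time / min: target / %, substrate / %): 0.667: 7, 94; 2.00: 16, 82; 3.00: 24, 72; 5.00: 38, 58; 8.00: 48, 38; 10.0: 55, 27
- ochre (time / min: target / %, substrate / %): 5.00: 43, 54; 15.0: 59, 16; 30.0: 39, 0; 40.0: 31, 0; 60.0: 24, 0; 80.0: 20, 0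

(readings scatter by 1.5 percentage points)

1. the target standing at 80 min, as a percentage of the substrate charged
2. concentration of dissolved gas in solution at 80 min, in percent of saturation

- at the start none of the gas phase is in solution

I take the substrate charge first. By hand, a pseudo-first-order loss keeps its constant at any charge, and within scatter it does here: violet gives 0.131 min⁻¹ at 19 mM, ochre 0.122 min⁻¹ at 13 mM, about the same. So in percent of the charge I expect violet to retrace ochre. On violet's clock the asked time is 10.5 turnovers, and this count, the loss constant times the time, is what I carry.

Next comes the catalyst. Both runs hold 0.19 mM, so they cannot show its effect. By hand it would rescale the clock, but that many turnovers leave 0.00282% of the substrate, so I expect little from it unless the later fall of target runs on it too.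

Then time. Ochre's target lost 7 percentage points from 40.0 min to 60.0 min, then less, 4 points, up to 80.0 min. So I commit to ochre's 20% for this flask.

The forecast says 26% and 98%: “Applying ochre's time-dependent decay from 25 to 80 min (factor about 0.45) gives about 26%”. My figure stands 6 points lower.

The flask gives 19.0% and 96.8%.

    gas phase ⇌ dissolved gas, rate k1*(csat - [dissolved gas]) (kL = 5.60 min⁻¹)
    target ⇌ isomer of the product (K = 4.70, k = 0.0477 min⁻¹)
    dissolved gas → decomposed reagent (k = 0.184 min⁻¹)
    substrate + dissolved gas + catalyst → catalyst + target (k = 12800 L² mol⁻² s⁻¹)

In this flask substrate falls under a fiftieth of its charge by 28.4 min, and half of the making of target is done by 6.15 min. Target meanwhile passes to the isomer of the product, half of that turnover done by 20.5 min, and at 80 min, which my estimate from violet's scattered readings counts as 10.5 turnovers, it holds 19.0% against 81.0% of the isomer, with the backward turnover 36% of the forward and the catalyst at 100%. Moved one at a time, the settings rank: time (2.7 points), then catalyst (0.31 points), then substrate (under 0.05 points).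

The same flask read at 20 min counts, on violet's clock, 2.62 turnovers, so I expect 7.29% substrate and, between ochre's readings, 52.3% target. It gives 7.16% and 53.4%.

The numbers in the tables were generated by integration with constants of no real substance.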